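Assumption: bisoflavolin L has no stereocentre and no hindered axis, so the "single enantiomer" is the achiral compound itself; the only stereocentres on the route are the transient C3 carbinols 5 and 12 (racemic), which are erased by dehydration.

**Retrosynthetic overview**
1. Bisoflavolin L 14 comes from its tetramethyl ether 13 by a final global O-demethylation.
2. Each pyranone ring C is cut at C3–C4: an N-heterocyclic carbene turns a salicylaldehyde carbon into an acyl-anion (Breslow) nucleophile that attacks the carbonyl of an O-tethered aryl ketone, and loss of water then gives the isoflavone.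
3. The keto-aldehydes come from salicylaldehydes and phenacyl bromides (O1–C2 bonds); alkylating the OH that sits next to C–Cl fixes the chlorine at C8.
4. The diaryl ether is cut between the 4'-bromophenyl group of the chlorinated isoflavone and the 3-OH of 3-hydroxy-4-methoxyacetophenone (Ullmann coupling); the acetyl group of the latter becomes the second phenacyl bromide.
5. Ring order: chlorinated chromone ring C first, then the diaryl ether, then the 7-oxygenated chromone ring C; rings A and B come intact from commercial aromatics.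

**Route**

Step 1
Reactants: 1 2-hydroxy-4,6-dimethoxybenzaldehyde
Product: 2 3-chloro-2-hydroxy-4,6-dimethoxybenzaldehyde
Conditions: NCS (1.05 equiv), MeCN, 0 °C to rt
Reagents that add atoms: N-chlorosuccinimide, O=C1CCC(=O)N1Cl
Why: Electrophilic aromatic chlorination of a strongly activated phenol goes ortho to the free OH (C3, also para to the 6-OMe) rather than to the more hindered C5 between two OMe groups, as in the known 3-halogenation of 2-hydroxy-4,6-dimethoxyaryl carbonyl compounds, and the formyl group limits it to monochlorination.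

Step 2
Reactants: 2 3-chloro-2-hydroxy-4,6-dimethoxybenzaldehyde; 3 2-bromo-1-(4-bromophenyl)ethan-1-one (4-bromophenacyl bromide)
Product: 4 2-[2-(4-bromophenyl)-2-oxoethoxy]-3-chloro-4,6-dimethoxybenzaldehyde
Conditions: K2CO3 (1.5 equiv), acetone, rt
Reagents that add atoms: none
Why: Williamson ether synthesis (SN2) of the acidic salicylaldehyde phenoxide on a very reactive phenacyl bromide runs at room temperature, below the threshold for Rap–Stoermer aldol closure to a benzofuran, and it commits the oxygen next to C–Cl to become O1 so that chlorine ends at C8.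

Step 3
Reactants: 4 2-[2-(4-bromophenyl)-2-oxoethoxy]-3-chloro-4,6-dimethoxybenzaldehyde
Product: 6 3-(4-bromophenyl)-8-chloro-5,7-dimethoxy-4H-chromen-4-one, via racemic 3-hydroxychroman-4-one 5 (not isolated)
Conditions: 2-(pentafluorophenyl)-6,7-dihydro-5H-pyrrolo[2,1-c][1,2,4]triazol-2-ium tetrafluoroborate (20 mol %), Et3N (20 mol %), THF, rt to 40 °C; then Burgess reagent (methyl N-(triethylammoniosulfonyl)carbamate, 2.5 equiv), 65 °C
Reagents that add atoms: none
Why: NHC-catalysed intramolecular crossed aldehyde–ketone benzoin reaction, in which the carbene converts the aldehyde carbon into an acyl-anion (Breslow) nucleophile that adds to the tethered aryl-ketone carbonyl and closes the six-membered ring C through the C3–C4 bond (C3 carbinol formed racemic with the achiral catalyst), followed by Burgess syn-dehydration of the tertiary alcohol, which removes that stereocentre and gives the conjugated chromone.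

Step 4
Reactants: 6 3-(4-bromophenyl)-8-chloro-5,7-dimethoxy-4H-chromen-4-one; 7 1-(3-hydroxy-4-methoxyphenyl)ethan-1-one (3-hydroxy-4-methoxyacetophenone)
Product: 8 3-[4-(5-acetyl-2-methoxyphenoxy)phenyl]-8-chloro-5,7-dimethoxy-4H-chromen-4-one
Conditions: CuI (copper monoiodide, 10 mol %), picolinic acid (20 mol %), K3PO4 (2 equiv), 4 Å MS, DMSO, 90 °C
Reagents that add atoms: none
Why: Ullmann-type copper-catalysed diaryl ether synthesis couples the unhindered aryl bromide with the guaiacol-type phenoxide, while the hindered, electron-rich C8–Cl bond and the methyl ketone do not react under these anhydrous, weakly basic conditions.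

Step 5
Reactants: 8 3-[4-(5-acetyl-2-methoxyphenoxy)phenyl]-8-chloro-5,7-dimethoxy-4H-chromen-4-one
Product: 9 3-{4-[5-(2-bromoacetyl)-2-methoxyphenoxy]phenyl}-8-chloro-5,7-dimethoxy-4H-chromen-4-one
Conditions: CuBr2 (2.1 equiv), EtOAc/CHCl3 (1:1), reflux
Reagents that add atoms: copper dibromide CuBr2, Br[Cu]Br
Why: Heterogeneous CuBr2 α-bromination of a ketone proceeds through the copper-bound enol of the only enolisable carbonyl and is known to leave electron-rich aromatic rings (here C6–H of the dimethoxychromone) unbrominated.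

Step 6
Reactants: 9 3-{4-[5-(2-bromoacetyl)-2-methoxyphenoxy]phenyl}-8-chloro-5,7-dimethoxy-4H-chromen-4-one; 10 2-hydroxy-4-methoxybenzaldehyde
Product: 11 2-{2-[3-(4-(8-chloro-5,7-dimethoxy-4-oxo-4H-chromen-3-yl)phenoxy)-4-methoxyphenyl]-2-oxoethoxy}-4-methoxybenzaldehyde
Conditions: K2CO3 (1.5 equiv), acetone (DMF co-solvent for solubility), rt
Reagents that add atoms: none
Why: Williamson ether synthesis as in step 2, mild enough that the existing chromone is not opened and the new keto-aldehyde does not undergo aldol closure.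

Step 7
Reactants: 11 2-{2-[3-(4-(8-chloro-5,7-dimethoxy-4-oxo-4H-chromen-3-yl)phenoxy)-4-methoxyphenyl]-2-oxoethoxy}-4-methoxybenzaldehyde
Product: 13 8-chloro-5,7-dimethoxy-3-{4-[2-methoxy-5-(7-methoxy-4-oxo-4H-chromen-3-yl)phenoxy]phenyl}-4H-chromen-4-one, via racemic 3-hydroxychroman-4-one 12 (not isolated)
Conditions: 2-(pentafluorophenyl)-6,7-dihydro-5H-pyrrolo[2,1-c][1,2,4]triazol-2-ium tetrafluoroborate (20 mol %), Et3N (20 mol %), THF, rt; then Burgess reagent (2.5 equiv), 65 °C
Reagents that add atoms: none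
Why: The same NHC-catalysed intramolecular crossed benzoin reaction, now on a less hindered 2-alkoxy-4-methoxybenzaldehyde, closes the second ring C through C3–C4 (racemic C3 carbinol), and Burgess dehydration of the tertiary, anisyl-type benzylic alcohol erases the stereocentre and gives the second isoflavone.

Step 8
Reactants: 13 8-chloro-5,7-dimethoxy-3-{4-[2-methoxy-5-(7-methoxy-4-oxo-4H-chromen-3-yl)phenoxy]phenyl}-4H-chromen-4-one
Product: 14 bisoflavolin L (8-chloro-5,7-dihydroxy-3-{4-[2-hydroxy-5-(7-hydroxy-4-oxo-4H-chromen-3-yl)phenoxy]phenyl}-4H-chromen-4-one)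
Conditions: BBr3 (12 equiv), CH2Cl2, −78 °C to rt; then MeOH, H2O
Reagents that add atoms: none
Why: Lewis-acid cleavage of aryl methyl ethers with BBr3 removes all four O-methyl groups (the chelated 5-OMe fastest), while the diaryl ether, the aryl chloride and both chromone rings are inert to it.

**Compound list**

1 | 2-hydroxy-4,6-dimethoxybenzaldehyde | O=Cc1c(O)cc(OC)cc1OC | starting material
2 | 3-chloro-2-hydroxy-4,6-dimethoxybenzaldehyde | O=Cc1c(O)c(Cl)c(OC)cc1OC | intermediate
3 | 2-bromo-1-(4-bromophenyl)ethan-1-one | O=C(CBr)c1ccc(Br)cc1 | starting material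
4 | 2-[2-(4-bromophenyl)-2-oxoethoxy]-3-chloro-4,6-dimethoxybenzaldehyde | O=Cc1c(OCC(=O)c2ccc(Br)cc2)c(Cl)c(OC)cc1OC | intermediate
5 | racemic 3-(4-bromophenyl)-8-chloro-3-hydroxy-5,7-dimethoxychroman-4-one (not isolated) | O=C1c2c(OC)cc(OC)c(Cl)c2OCC1(O)c1ccc(Br)cc1 | intermediate
6 | 3-(4-bromophenyl)-8-chloro-5,7-dimethoxy-4H-chromen-4-one | O=c1c(-c2ccc(Br)cc2)coc2c(Cl)c(OC)cc(OC)c12 | intermediate
7 | 1-(3-hydroxy-4-methoxyphenyl)ethan-1-one | CC(=O)c1ccc(OC)c(O)c1 | starting material
8 | 3-[4-(5-acetyl-2-methoxyphenoxy)phenyl]-8-chloro-5,7-dimethoxy-4H-chromen-4-one | CC(=O)c1ccc(OC)c(Oc2ccc(-c3coc4c(Cl)c(OC)cc(OC)c4c3=O)cc2)c1 | intermediate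
9 | 3-{4-[5-(2-bromoacetyl)-2-methoxyphenoxy]phenyl}-8-chloro-5,7-dimethoxy-4H-chromen-4-one | O=C(CBr)c1ccc(OC)c(Oc2ccc(-c3coc4c(Cl)c(OC)cc(OC)c4c3=O)cc2)c1 | intermediate
10 | 2-hydroxy-4-methoxybenzaldehyde | O=Cc1ccc(OC)cc1O | starting material
11 | 2-{2-[3-(4-(8-chloro-5,7-dimethoxy-4-oxo-4H-chromen-3-yl)phenoxy)-4-methoxyphenyl]-2-oxoethoxy}-4-methoxybenzaldehyde | O=Cc1ccc(OC)cc1OCC(=O)c1ccc(OC)c(Oc2ccc(-c3coc4c(Cl)c(OC)cc(OC)c4c3=O)cc2)c1 | intermediate
12 | racemic 8-chloro-3-{4-[5-(3-hydroxy-7-methoxy-4-oxochroman-3-yl)-2-methoxyphenoxy]phenyl}-5,7-dimethoxy-4H-chromen-4-one (not isolated) | O=C1c2ccc(OC)cc2OCC1(O)c1ccc(OC)c(Oc2ccc(-c3coc4c(Cl)c(OC)cc(OC)c4c3=O)cc2)c1 | intermediate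
13 | 8-chloro-5,7-dimethoxy-3-{4-[2-methoxy-5-(7-methoxy-4-oxo-4H-chromen-3-yl)phenoxy]phenyl}-4H-chromen-4-one (tetra-O-methylbisoflavolin L) | O=c1c(-c2ccc(OC)c(Oc3ccc(-c4coc5c(Cl)c(OC)cc(OC)c5c4=O)cc3)c2)coc2cc(OC)ccc12 | intermediate
14 | bisoflavolin L | O=c1c(-c2ccc(O)c(Oc3ccc(-c4coc5c(Cl)c(O)cc(O)c5c4=O)cc3)c2)coc2cc(O)ccc12 | target

**Totals**

Total step count: 8. Longest linear sequence: 8 steps (1 to 14).

**Steps most likely to fail, with fallbacks**

Step 3 (carbene addition to a di-ortho-substituted, electron-rich aldehyde; competing aldol closure to a benzofuran). The fallback replaces the catalytic benzoin by a stoichiometric acyl anion and makes the same C3–C4 bond by alkylation. It sets out from compound 2. Propane-1,3-dithiol with catalytic BF3·OEt2 in CH2Cl2 gives 6-chloro-2-(1,3-dithian-2-yl)-3,5-dimethoxyphenol F4. Its O,C-dianion (n-BuLi, 2.2 equiv, THF, −78 to −20 °C) is alkylated at carbon with 4-bromobenzyl bromide to give 2-[2-(4-bromobenzyl)-1,3-dithian-2-yl]-6-chloro-3,5-dimethoxyphenol F5. Alkylative hydrolysis (MeI, CaCO3, aqueous MeCN, 60 °C) unmasks the deoxybenzoin 2-(4-bromophenyl)-1-(3-chloro-2-hydroxy-4,6-dimethoxyphenyl)ethan-1-one F6. Heating F6 with N,N-dimethylformamide dimethyl acetal in toluene at 100 °C adds C2 and closes the pyranone through the only free OH (the one next to C–Cl). The fallback comes back to the route at compound 6.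

Step 4 (Ullmann coupling on a base-sensitive chromone at 90 °C). The fallback moves the coupling to a room-temperature-type oxidative manifold by reversing the role of the aryl partner. It sets out from compound 6. Miyaura borylation (B2pin2, KOAc, PdCl2(dppf) 3 mol %, dioxane, 85 °C; the hindered C8–Cl bond stays) gives 8-chloro-5,7-dimethoxy-3-[4-(4,4,5,5-tetramethyl-1,3,2-dioxaborolan-2-yl)phenyl]-4H-chromen-4-one F7. Chan–Lam coupling of F7 with phenol 7 (Cu(OAc)2 20 mol %, pyridine, B(OH)3 additive, 4 Å MS, MeCN, air, 60 °C) forms the diaryl ether without strong base. The fallback comes back to the route at compound 8.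

Step 1 (C3 versus C5 chlorination of the aldehyde). The fallback installs chlorine later, under substrate control of the chromone instead of phenol direction. It sets out from compound 1. O-Alkylation of 1 with 3 (K2CO3, acetone, rt) gives 2-[2-(4-bromophenyl)-2-oxoethoxy]-4,6-dimethoxybenzaldehyde F1. The same carbene-catalysed benzoin closure gives racemic 3-(4-bromophenyl)-3-hydroxy-5,7-dimethoxychroman-4-one F2, and Burgess dehydration gives 3-(4-bromophenyl)-5,7-dimethoxy-4H-chromen-4-one F3. Chlorination of F3 with NCS (DMF, rt) is expected at C8, the usual site of electrophilic halogenation in 5,7-dimethoxy(iso)flavones. The fallback comes back to the route at compound 6.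

**Further compounds**

F1 | step 1 | 2-[2-(4-bromophenyl)-2-oxoethoxy]-4,6-dimethoxybenzaldehyde | O=Cc1c(OCC(=O)c2ccc(Br)cc2)cc(OC)cc1OC
F2 | step 1 | racemic 3-(4-bromophenyl)-3-hydroxy-5,7-dimethoxychroman-4-one | O=C1c2c(OC)cc(OC)cc2OCC1(O)c1ccc(Br)cc1
F3 | step 1 | 3-(4-bromophenyl)-5,7-dimethoxy-4H-chromen-4-one | O=c1c(-c2ccc(Br)cc2)coc2cc(OC)cc(OC)c12
F4 | step 3 | 6-chloro-2-(1,3-dithian-2-yl)-3,5-dimethoxyphenol | Oc1c(Cl)c(OC)cc(OC)c1C1SCCCS1
F5 | step 3 | 2-[2-(4-bromobenzyl)-1,3-dithian-2-yl]-6-chloro-3,5-dimethoxyphenol | Oc1c(Cl)c(OC)cc(OC)c1C1(Cc2ccc(Br)cc2)SCCCS1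
F6 | step 3 | 2-(4-bromophenyl)-1-(3-chloro-2-hydroxy-4,6-dimethoxyphenyl)ethan-1-one | O=C(Cc1ccc(Br)cc1)c1c(O)c(Cl)c(OC)cc1OC
F7 | step 4 | 8-chloro-5,7-dimethoxy-3-[4-(4,4,5,5-tetramethyl-1,3,2-dioxaborolan-2-yl)phenyl]-4H-chromen-4-one | CC1(C)OB(c2ccc(-c3coc4c(Cl)c(OC)cc(OC)c4c3=O)cc2)OC1(C)C
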